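The data are calculated with constants of no real substance; scatter was added.

The beta flask is not slow but stopped: from 3.00 min to 6.00 min its D readings differ by 1.1 percentage points at most, against a scatter of 1 point, and its E readings average 36.4%. The question is therefore what a change can still bring.

| flask | E | X | temperature | remark | time |
|---|---|---|---|---|---|
| beta | 0.10 M | 0.060 M | 25 °C | the very flask that is asked about, followed so far |  |
| theta | 0.20 M | 0.060 M | 31 °C | run made earlier |  |
| flask | 0.10 M | 0.0600 M | 25 °C |  | 8.0 min |

- beta (time / min: D / %, E / %): 0.500: 12.5, 50.0; 1.50: 13.9, 38.9; 3.00: 15.0, 36.6; 5.00: 14.6, 35.4; 6.00: 15.7, 37.2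
- theta (time / s: D / %, E / %): 10.0: 0.2, 86.9; 15.0: 2.0, 81.3; 25.0: 6.0, 77.8; 50.0: 5.5, 71.8; 90.0: 5.7, 68.4

(standard deviation of a reading: 1 percentage point)

- Monday's: at 8.0 min take out 90% of the D then present, then wait 15 min
- Tuesday's: at 8.0 min add X, 100% of the amount charged, then wait 15 min
- Sunday's: at 8.0 min raise the temperature by 10 K, then wait 15 min
- Friday's: change nothing and wait 15 min more

- solid, in amounts per volume of the solution: E
- what is taken out of D is counted as made
- at the start none of E is in solution
- additions bring no volume worth counting

* D, in percent of the E first charged, at 8.0 min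
* the option that brings most further D ("none" if no option brings more than 2 percentage points) (Monday's / Tuesday's / Sunday's / Friday's / none)
* D present, with what was taken out counted in, in percent of the E first charged, after Tuesday's
* D present, with what was taken out counted in, in percent of the E first charged, after Sunday's

In the beta flask X is charged at 60.0% of the E. The D readings from 3.00 min on average 15.1% of E, which reads as 25.2% of the X charged. This reading gives the dose yield, the fraction of a charge of X that ends as D. The theta run, with twice the E and the same X, though at 31 °C, reads 19.1%, lower, so more E did not show more D per X.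

Two views part over Tuesday's. The first says the gain follows the E still standing. That is the forecast, which gives 15% now, Tuesday's as best, 24.5% after Tuesday's and 15.2% after Sunday's, on the ground that “about 40 % of E remains, so E now limits”.

The second view, mine, says the gain follows the dose of X. A new dose equal to the first, at the same yield, gives 15 points, less than the E standing, so I put D after Tuesday's at 30.2%.

The flask gives 14.0% at 8.0 min. Tuesday's is best, adding 18 points to reach 32.1%, and Sunday's ends at 13.1%. The dose view falls short by 1.9 points, the forecast by 7.6 points.

    L + X → D (k = 0.890 M⁻¹ s⁻¹, Ea = 51.0 kJ mol⁻¹)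
    2 X → Z (k = 0.740 M⁻¹ s⁻¹, Ea = 47.0 kJ mol⁻¹)
    D ⇌ J (K = 0.590, k = 0.0400 s⁻¹, Ea = 90.0 kJ mol⁻¹, ΔH = 13.0 kJ mol⁻¹)
    E ⇌ L, rate k4*(cs4 - [L]) while solid is left; crystals form when [L] > cs4 (solubility = 41.0 mM, k = 0.110 s⁻¹)
    (constants at 25 °C)

On the result, the first dose in this flask has a dose yield of 23.4% and the second 30.2%. In the neighbour with X at 24.0% of E, where E stands at 74.7%, the carried yield asks for 6.04% D and the neighbour gives 5.61%. In the neighbour with X at 240% of E, solid E is at 0% and D reaches 43.8%, below the 60.4% asked, so there the dose figure overshoots and the E view has its region. This flask is at rest: X, the limiting reagent, is at 0% of its charge at 8.00 min, ten times the time moves D by nothing, and E still stands at 36.7% at 80.0 min.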